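My flask holds a racemic pair of substrates, a coupling partner and a single-handed catalyst, and I begin with an easy division.

| setting | south | south-east | flask |
|---|---|---|---|
| left-handed substrate | 0.80 M | 0.80 M | 0.80 M |
| right-handed substrate | 0.80 M | 0.80 M | 0.80 M |
| coupling partner | 0.88 M | 0.88 M | 0.880 M |
| precatalyst | 4 mM | 4 mM | 4.0 mM |
| added ligand | 4.8 mM | 11 mM | 7.1 mM |
| remark | run made earlier | run made earlier |  |
| time |  |  | 2.0 d |

- south (time / h: left-handed product / %, right-handed product / %): 6.00: 17.2, 6.3; 12.0: 26.1, 10.0; 15.0: 28.2, 11.6; 25.0: 33.8, 14.2; 30.0: 33.9, 14.4
- south-east (time / h: left-handed product / %, right-handed product / %): 6.00: 17.8, 6.8; 12.0: 25.8, 10.1; 15.0: 27.4, 11.0; 25.0: 31.8, 15.3; 30.0: 33.5, 15.1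

(readings scatter by 0.5 percentage points)

- free catalyst is single-handed; left-handed substrate and right-handed substrate are mirror images of each other, charged as a racemate, each of them at the stated concentration
- the earlier runs were read with a standard deviation of 0.5 percentage points
- an excess is below zero if the other one leads

- excess of left-handed product over right-handed product in the product at 2.5 h
- excess of left-handed product over right-handed product in the product at 2.0 d
- part of the left-handed substrate and right-handed substrate charged together that has reacted at 2.0 d

I assume that each substrate molecule consumed takes one coupling partner. The coupling partner is then the limiting reagent, with 0.880 M charged against 1.60 M of substrates together. The partner ceiling, meaning the coupling partner charged over both substrates charged together, is 55.0%. The south run has the same ceiling, and at 30.0 h its products reach 48.3%. The south-east run reaches 48.6% with ligand at 11 mM instead of 4.8 mM, so I expect the flask, at 7.1 mM, to follow the same curve. The last two south readings gain 0.3 percentage points against a scatter of 0.5 points per reading, so they do not show where the curve stops. I therefore place the flask's conversion at 2.0 d between the last south reading and the ceiling.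

The forecast gives 49%, 37.5% and 51.5%, reasoning that “Partner depletion would give about 52% at 48 h”.

The flask gives 48.9%, 36.9% and 53.4%, and the forecast holds on each.

    free catalyst + left-handed substrate ⇌ catalyst intermediate A (K = 1.20 M⁻¹, k = 5250 M⁻¹ h⁻¹)
    free catalyst + right-handed substrate ⇌ catalyst intermediate B (K = 1.80 M⁻¹, k = 3230 M⁻¹ h⁻¹)
    coupling partner + catalyst intermediate A → free catalyst + left-handed product (k = 769 M⁻¹ h⁻¹)
    coupling partner + catalyst intermediate B → free catalyst + right-handed product (k = 159 M⁻¹ h⁻¹)
    free catalyst + added ligand ⇌ idle complex, settled at all times (K = 39.5 M⁻¹)
    precatalyst ⇌ free catalyst (K = 3.01, k = 0.119 h⁻¹)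
    coupling partner ⇌ dormant form (K = 2.50, k = 0.265 h⁻¹)

The flask has a dormant form that the ceiling does not count: 0.397 M at 0.200 d, but 0.0240 M at 2.00 d. By then the coupling partner stands at 0.41% of its charge, and the flask's conversion is 97.1% of the ceiling. The neighbour flask, charged with 0.22 M of coupling partner, has a ceiling of 13.7%. At the same time its coupling partner stands at 0.17% of its charge, and its conversion is 13.6%.

(The earlier runs and the new flask come from a simulation for substances that don't exist.)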